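**Strategy.** The decalin (C1 = quaternary carbon bearing CH3 and CH2OAr, Ar = 6,8-dimethoxycoumarin-7-yl; C2, C4a, C5 methyl-bearing; C6 ketone; C8a ring-fusion CH) is opened across the ring-fusion bond C4a–C8a together with C1–C2. Ring B, with the contiguous stereocentres C1, C2, C4a and C8a, is a Diels–Alder retron once a C3=C4 double bond is added, and ring A is the tether. An intramolecular Diels–Alder reaction of the acyclic all-E trienoate ethyl (2E,7S,8E,10E)-2,7,8-trimethyl-6-oxododeca-2,8,10-trienoate thus closes both rings and sets four stereocentres at once, relayed from the single C5 methyl centre bought as (R)-but-3-yn-2-ol. Hydrogenation, redox adjustment and Mitsunobu etherification with isofraxidin complete the synthesis.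

Key step: step 7

Remark on the chemistry: the palladium/zinc propargylation of step 2 is assumed to follow its established course (anti oxidative addition, cyclic SE2′ addition, net inversion), so that the (R)-alcohol 1 leads to the (S)-methyl centre. Acyclic intermediates carry their own chain numbering: chain C7 becomes decalin C5, chain C3 and C8 become C8a and C4a, chain C2 and C11 become C1 and C2.

Step 1
Reactants: 1 (R)-but-3-yn-2-ol
Product: 2 (R)-but-3-yn-2-yl methanesulfonate
Conditions: MsCl, Et3N, CH2Cl2, −78 → 0 °C
Reagents that add atoms: methanesulfonyl chloride, CS(=O)(=O)Cl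
Why: O-sulfonylation of a secondary alcohol, which leaves the C–O bond and therefore the configuration untouched.

Step 2
Reactants: 2 (R)-but-3-yn-2-yl methanesulfonate; 3 pent-4-enal
Product: 4 (3S,4R)-3-methyloct-7-en-1-yn-4-ol
Conditions: Pd(OAc)2 (5 mol %), PPh3 (5 mol %), Et2Zn (3 equiv), THF, −78 → −20 °C
Reagents that add atoms: none
Why: Marshall propargylation, in which zerovalent palladium (generated in situ) displaces the mesylate anti and transmetalation gives a chiral allenylzinc that adds to the aldehyde through a cyclic SE2′ transition state, so the methyl-bearing C3 should be set as S by chirality transfer (net inversion) and the carbinol C4 mainly anti (4R); the minor C4 epimer is carried along because C4 becomes a ketone in step 6.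

Step 3
Reactants: 4 (3S,4R)-3-methyloct-7-en-1-yn-4-ol
Product: 6 (1E,3S,4R)-1-iodo-2,3-dimethylocta-1,7-dien-4-ol, via alkenylalane 5 (not isolated)
Conditions: AlMe3 (3 equiv), Cp2ZrCl2 (0.3 equiv), CH2Cl2, 0 °C → rt; then I2, THF, −30 → 0 °C
Reagents that add atoms: trimethylaluminium, C[Al](C)C; iodine, II
Why: Negishi zirconium-catalysed carboalumination adds methyl and aluminium syn across the terminal alkyne (methyl to the internal carbon) and iodinolysis proceeds with retention, giving the E-alkenyl iodide, while the terminal alkene reacts far more slowly and C3/C4 are untouched.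

Step 4
Reactants: 6 (1E,3S,4R)-1-iodo-2,3-dimethylocta-1,7-dien-4-ol; 7 ethyl methacrylate
Product: 8 ethyl (2E,6R,7S,8E)-6-hydroxy-9-iodo-2,7,8-trimethylnona-2,8-dienoate
Conditions: second-generation Grubbs catalyst (5 mol %), ethyl methacrylate (10 equiv), CH2Cl2, 40 °C
Reagents that add atoms: none
Why: Olefin cross-metathesis between the monosubstituted alkene and the 1,1-disubstituted acrylate, which should give the thermodynamically favoured E-trisubstituted enoate and leave the hindered, electron-poor iodoalkene alone.

Step 5
Reactants: 8 ethyl (2E,6R,7S,8E)-6-hydroxy-9-iodo-2,7,8-trimethylnona-2,8-dienoate; 9 (E)-prop-1-enylboronic acid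
Product: 10 ethyl (2E,6R,7S,8E,10E)-6-hydroxy-2,7,8-trimethyldodeca-2,8,10-trienoate
Conditions: Pd(dppf)Cl2 (5 mol %), K3PO4, THF/H2O, rt
Reagents that add atoms: none
Why: Suzuki–Miyaura coupling, which proceeds with retention of both alkene geometries and should therefore deliver the (8E,10E)-diene with the tether trans and the C8 methyl cis to the propenyl unit.

Step 6
Reactants: 10 ethyl (2E,6R,7S,8E,10E)-6-hydroxy-2,7,8-trimethyldodeca-2,8,10-trienoate
Product: 11 ethyl (2E,7S,8E,10E)-2,7,8-trimethyl-6-oxododeca-2,8,10-trienoate
Conditions: Dess–Martin periodinane, NaHCO3, CH2Cl2, 0 °C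
Reagents that add atoms: none
Why: Dess–Martin oxidation under buffered, non-basic conditions should convert both C6 epimers into one ketone without enolising the adjacent C7 stereocentre; the product is used at once.

Step 7
Reactants: 11 ethyl (2E,7S,8E,10E)-2,7,8-trimethyl-6-oxododeca-2,8,10-trienoate
Product: 12 ethyl (1S,2S,4aR,5S,8aS)-1,2,4a,5-tetramethyl-6-oxo-1,2,4a,5,6,7,8,8a-octahydronaphthalene-1-carboxylate
Conditions: Me2AlCl (3 equiv), CH2Cl2, −78 → 0 °C
Reagents that add atoms: none
Why: Lewis-acid-promoted intramolecular Diels–Alder reaction (type 1 cyclisation of a 1,7,9-decatriene; closest precedent: Me2AlCl- or EtAlCl2-promoted cyclisations of (E)-2-methyl-2,8,10-trienoates and -trienals to trans-fused octalins bearing a quaternary carbon), in which the aluminium-complexed enoate C2=C3 adds suprafacially across the C8=C9–C10=C11 diene in a concerted, asynchronous [4+2] process that forms C3–C8 (the ring-fusion bond C8a–C4a) and C2–C11 (C1–C2). Ring A (C4a–C5–C6–C7–C8–C8a) closes as the six-membered ring spanned by the four-carbon keto tether (bond C4a–C8a), and ring B (C1–C2–C3=C4–C4a–C8a) is the cyclohexene created by the cycloaddition itself. The E-enoate fixes C1 against C8a (C8a–H cis to the ester, C1 methyl cis to the tether), the E,E-diene fixes C2 against C4a (propenyl methyl and tether outside, C8 methyl inside), and the endo orientation of the complexed ester with the tether anti links the two pairs, giving the trans ring fusion, the ester cis to the C2 methyl and the C1 methyl cis to the angular methyl. The absolute sense comes from the C7 (S) centre: in the chair-like tether its methyl group sits pseudo-equatorial and anti to the incoming dienophile while its hydrogen eclipses the diene, so only one diene face should be attacked and C7 becomes the equatorial C5 methyl of the product. The step needs endo over exo selectivity (the exo mode would give the cis-fused octalin), which Lewis-acid complexation of the E-configured ester should secure, and facial selectivity, which the C7 methyl group should secure; the sp2 ketone carbon in the tether adds no competing axial substituent. The C5 centre so obtained is also the thermodynamically preferred equatorial α-methyl ketone, so later enolisation cannot scramble it.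

Step 8
Reactants: 12 ethyl (1S,2S,4aR,5S,8aS)-1,2,4a,5-tetramethyl-6-oxo-1,2,4a,5,6,7,8,8a-octahydronaphthalene-1-carboxylate
Product: 13 ethyl (1S,2S,4aR,5S,8aS)-1,2,4a,5-tetramethyl-6-oxodecahydronaphthalene-1-carboxylate
Conditions: H2 (1 atm), 10% Pd/C, EtOAc, rt
Reagents that add atoms: none
Why: Heterogeneous catalytic hydrogenation of the cis-disubstituted ring alkene, which creates no stereocentre (C3 and C4 become CH2) and leaves ketone and ester untouched.

Step 9
Reactants: 13 ethyl (1S,2S,4aR,5S,8aS)-1,2,4a,5-tetramethyl-6-oxodecahydronaphthalene-1-carboxylate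
Product: 14 (1S,2R,4aS,5S,6S,8aR)-5-(hydroxymethyl)-1,5,6,8a-tetramethyldecahydronaphthalen-2-ol
Conditions: LiAlH4, THF, 0 °C → reflux
Reagents that add atoms: none
Why: LiAlH4 reduction of the hindered ester to the neopentyl-type primary alcohol with concomitant reduction of the ketone, expected mainly to the axial alcohol by equatorial attack (the axial face is shielded by the angular methyl); this carbinol centre is destroyed again in step 10, so its configuration is of no consequence.

Step 10
Reactants: 14 (1S,2R,4aS,5S,6S,8aR)-5-(hydroxymethyl)-1,5,6,8a-tetramethyldecahydronaphthalen-2-ol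
Product: 15 (1S,4aS,5S,6S,8aR)-5-(hydroxymethyl)-1,5,6,8a-tetramethyloctahydronaphthalen-2(1H)-one
Conditions: aq. NaOCl (1.1 equiv), AcOH, 0 °C → rt
Reagents that add atoms: none
Why: Stevens oxidation (hypochlorous acid in acetic acid), which oxidises secondary alcohols chemoselectively in the presence of primary ones, here helped by the neopentyl hindrance of the CH2OH group; the α-methyl centre stays in its equatorial, thermodynamic configuration.

Step 11
Reactants: 15 (1S,4aS,5S,6S,8aR)-5-(hydroxymethyl)-1,5,6,8a-tetramethyloctahydronaphthalen-2(1H)-one; 16 isofraxidin (7-hydroxy-6,8-dimethoxy-2H-chromen-2-one)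
Product: 17 6,8-dimethoxy-7-{[(1S,2S,4aR,5S,8aS)-1,2,4a,5-tetramethyl-6-oxodecahydronaphthalen-1-yl]methoxy}-2H-chromen-2-one
Conditions: PPh3, DIAD, THF (about 3 M), sonication, 25 → 40 °C
Reagents that add atoms: none
Why: Mitsunobu etherification, in which the acidic coumarin phenol protonates the betaine and its phenoxide displaces the alkoxyphosphonium group at the primary CH2 (no stereocentre involved); high concentration with sonication is the known remedy for neopentyl alcohols and ortho-disubstituted phenols.

**Compound list**

1 | (R)-but-3-yn-2-ol | C#C[C@@H](C)O | starting material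
2 | (R)-but-3-yn-2-yl methanesulfonate | C#C[C@@H](C)OS(C)(=O)=O | intermediate
3 | pent-4-enal | C=CCCC=O | starting material
4 | (3S,4R)-3-methyloct-7-en-1-yn-4-ol | C#C[C@H](C)[C@H](O)CCC=C | intermediate
5 | dimethyl{(1E,3S,4R)-4-[(dimethylalumanyl)oxy]-2,3-dimethylocta-1,7-dien-1-yl}alumane (alkenylalane, not isolated) | C[Al](C)/C=C(C)/[C@H](C)[C@H](O[Al](C)C)CCC=C | intermediate
6 | (1E,3S,4R)-1-iodo-2,3-dimethylocta-1,7-dien-4-ol | I/C=C(C)/[C@H](C)[C@H](O)CCC=C | intermediate
7 | ethyl methacrylate | C=C(C)C(=O)OCC | starting material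
8 | ethyl (2E,6R,7S,8E)-6-hydroxy-9-iodo-2,7,8-trimethylnona-2,8-dienoate | I/C=C(C)/[C@H](C)[C@H](O)CC/C=C(\C)C(=O)OCC | intermediate
9 | (E)-prop-1-enylboronic acid | C/C=C/B(O)O | starting material
10 | ethyl (2E,6R,7S,8E,10E)-6-hydroxy-2,7,8-trimethyldodeca-2,8,10-trienoate | C/C=C/C=C(C)/[C@H](C)[C@H](O)CC/C=C(\C)C(=O)OCC | intermediate
11 | ethyl (2E,7S,8E,10E)-2,7,8-trimethyl-6-oxododeca-2,8,10-trienoate | C/C=C/C=C(C)/[C@H](C)C(=O)CC/C=C(\C)C(=O)OCC | intermediate
12 | ethyl (1S,2S,4aR,5S,8aS)-1,2,4a,5-tetramethyl-6-oxo-1,2,4a,5,6,7,8,8a-octahydronaphthalene-1-carboxylate | CCOC(=O)[C@]1(C)[C@H]2CCC(=O)[C@@H](C)[C@]2(C)C=C[C@@H]1C | intermediate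
13 | ethyl (1S,2S,4aR,5S,8aS)-1,2,4a,5-tetramethyl-6-oxodecahydronaphthalene-1-carboxylate | CCOC(=O)[C@]1(C)[C@H]2CCC(=O)[C@@H](C)[C@]2(C)CC[C@@H]1C | intermediate
14 | (1S,2R,4aS,5S,6S,8aR)-5-(hydroxymethyl)-1,5,6,8a-tetramethyldecahydronaphthalen-2-ol | OC[C@]1(C)[C@H]2CC[C@@H](O)[C@@H](C)[C@]2(C)CC[C@@H]1C | intermediate
15 | (1S,4aS,5S,6S,8aR)-5-(hydroxymethyl)-1,5,6,8a-tetramethyloctahydronaphthalen-2(1H)-one | OC[C@]1(C)[C@H]2CCC(=O)[C@@H](C)[C@]2(C)CC[C@@H]1C | intermediate
16 | isofraxidin (7-hydroxy-6,8-dimethoxy-2H-chromen-2-one) | COc1cc2ccc(=O)oc2c(OC)c1O | starting material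
17 | 6,8-dimethoxy-7-{[(1S,2S,4aR,5S,8aS)-1,2,4a,5-tetramethyl-6-oxodecahydronaphthalen-1-yl]methoxy}-2H-chromen-2-one | COc1cc2ccc(=O)oc2c(OC)c1OC[C@]1(C)[C@H]2CCC(=O)[C@@H](C)[C@]2(C)CC[C@@H]1C | target

**Step count.** Total: 11 steps. Longest linear sequence: 11 steps (from 1).

**Steps most likely to fail**

Step 7. The cycloaddition may discriminate poorly between the endo (trans-fused) and exo (cis-fused) modes or between the two diene faces. The hindered enoate may also react so slowly that Lewis-acid-induced enolisation at C7 or cationic isomerisation of the diene competes. Any C5 epimer formed would have to be separated before base is applied. The fallback sets out from 10 and switches to the far more reactive enal dienophile. DIBAL-H (CH2Cl2, −78 °C) should reduce the ester to (2E,6R,7S,8E,10E)-2,7,8-trimethyldodeca-2,8,10-triene-1,6-diol F1. Excess Dess–Martin periodinane with NaHCO3 should oxidise both alcohols to (2E,7S,8E,10E)-2,7,8-trimethyl-6-oxododeca-2,8,10-trienal F2. This α-methyl enal should cyclise with Me2AlCl (2.2 equiv) already at −78 °C, the classical trienal variant for trans-octalins carrying a formyl-bearing quaternary carbon, to (1S,2S,4aR,5S,8aS)-1,2,4a,5-tetramethyl-6-oxo-1,2,4a,5,6,7,8,8a-octahydronaphthalene-1-carbaldehyde F3. Hydrogenation (H2, Pd/C) should then give (1S,2S,4aR,5S,8aS)-1,2,4a,5-tetramethyl-6-oxodecahydronaphthalene-1-carbaldehyde F4. Chemoselective reduction of the aldehyde in the presence of the ketone (NaBH4, EtOH/CH2Cl2, −78 °C) comes back to the route at 15.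

Step 11. The alkoxyphosphonium ion of the neopentyl-type alcohol may resist SN2 attack by the ortho-disubstituted phenoxide, so that the betaine is consumed unproductively. The fallback sets out from 15 and separates activation from displacement. Tf2O with 2,6-lutidine (CH2Cl2, −78 °C) should give [(1S,2S,4aR,5S,8aS)-1,2,4a,5-tetramethyl-6-oxodecahydronaphthalen-1-yl]methyl trifluoromethanesulfonate F5. Its much better leaving group should be displaced by the caesium salt of 16 (Cs2CO3, DMF, 50 °C), coming back to the route at 17.

Step 4. Cross-metathesis with the 1,1-disubstituted acrylate may stall through slow turnover, self-metathesis of the terminal alkene or alkene migration by ruthenium hydrides. The fallback sets out from 6 and builds the enoate by carbonyl olefination instead. OsO4 (cat.)/NaIO4 with 2,6-lutidine in dioxane/H2O should cleave only the terminal alkene, and the resulting hydroxy aldehyde closes to the lactol (5R)-5-[(2S,3E)-4-iodo-3-methylbut-3-en-2-yl]oxolan-2-ol F6 (anomeric mixture). Wittig reaction with ethyl 2-(triphenylphosphoranylidene)propanoate (toluene, 80 °C) should open the lactol and give the E-enoate, coming back to the route at 8.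

**Further compounds**

F1 | step 7 | (2E,6R,7S,8E,10E)-2,7,8-trimethyldodeca-2,8,10-triene-1,6-diol | C/C=C/C=C(C)/[C@H](C)[C@H](O)CC/C=C(\C)CO
F2 | step 7 | (2E,7S,8E,10E)-2,7,8-trimethyl-6-oxododeca-2,8,10-trienal | C/C=C/C=C(C)/[C@H](C)C(=O)CC/C=C(\C)C=O
F3 | step 7 | (1S,2S,4aR,5S,8aS)-1,2,4a,5-tetramethyl-6-oxo-1,2,4a,5,6,7,8,8a-octahydronaphthalene-1-carbaldehyde | O=C[C@]1(C)[C@H]2CCC(=O)[C@@H](C)[C@]2(C)C=C[C@@H]1C
F4 | step 7 | (1S,2S,4aR,5S,8aS)-1,2,4a,5-tetramethyl-6-oxodecahydronaphthalene-1-carbaldehyde | O=C[C@]1(C)[C@H]2CCC(=O)[C@@H](C)[C@]2(C)CC[C@@H]1C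
F5 | step 11 | [(1S,2S,4aR,5S,8aS)-1,2,4a,5-tetramethyl-6-oxodecahydronaphthalen-1-yl]methyl trifluoromethanesulfonate | O=S(=O)(OC[C@]1(C)[C@H]2CCC(=O)[C@@H](C)[C@]2(C)CC[C@@H]1C)C(F)(F)F
F6 | step 4 | (5R)-5-[(2S,3E)-4-iodo-3-methylbut-3-en-2-yl]oxolan-2-ol (anomeric mixture) | I/C=C(C)/[C@H](C)[C@H]1CCC(O)O1
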